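**Plan**
- Retrosynthesis: the ring bonds C4–C5 and C6–C7 of the hexahydroinden-4-one are cut, which takes the enone carbons C5=C6 out as an alkyne and leaves a bicyclic cyclobutanone. In the side chain the 2',3'-alkene is traced back by a 1,3-transposition to a 1',2'-alkene with a 3'-hydroxyl; further cuts are C(sp)–C(sp2), the carbinol C–C bond and aryl–CH2.
- Forward order: the cyclopentane ring is bought as 1,2-dimethylcyclopentene, the four-membered ring comes from a ketene [2+2], and the six-membered enone ring arises by two-carbon expansion of that cyclobutanone in the step that also joins the side chain. The skipped diene is unveiled afterwards.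
- Enabling feature: the strained acyl–CH2 bond C6–C7 of (1R,5R)-1,5-dimethylbicyclo[3.2.0]heptan-6-one (the other acyl bond ends at quaternary C5), together with a 1,3-enyne whose alkene fixes the alkyne orientation. That alkene is a temporary helper, removed by the transposition.
- Stereochemistry: the suprafacial [2+2] makes the two quaternary carbons cis, and resolution as the (R,R)-hydrobenzoin ketal gives the absolute configuration; both centres are untouched afterwards. The (E)-alkene comes from the retro-ene step of an allylic diazene whose (Z)-dienyl precursor is set by anti-carbomagnesiation.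

Key step: step 13

Remark: the side-chain carbinol carbon made in step 9 is carried as both configurations (SMILES left open at that atom) because step 15 erases it; racemates 2 and 3 are written as the enantiomer that is carried on. Ar = 2-(tert-butyldimethylsilyloxy)-5-methoxy-3-methylphenyl.

**Step 1**
Reactants: 1 1,2-dimethylcyclopentene
Product: 2 rac-(1S,5R)-7,7-dichloro-1,5-dimethylbicyclo[3.2.0]heptan-6-one
Conditions: Cl3CCOCl, Zn–Cu couple, Et2O/DME, 25 °C (ultrasound)
Reagents that add atoms: trichloroacetyl chloride ClC(=O)C(Cl)(Cl)Cl (delivered as dichloroketene)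
Why: Ketene–alkene [2+2] cycloaddition of dichloroketene, generated by zinc dechlorination, across the electron-rich tetrasubstituted alkene; suprafacial addition to the alkene places the two new quaternary carbons cis (racemic).

**Step 2**
Reactants: 2 rac-(1S,5R)-7,7-dichloro-1,5-dimethylbicyclo[3.2.0]heptan-6-one
Product: 3 rac-(1R,5R)-1,5-dimethylbicyclo[3.2.0]heptan-6-one
Conditions: Zn dust, AcOH, 70 °C
Reagents that add atoms: none
Why: Reductive dechlorination of an α,α-dichloroketone by zinc in acetic acid through zinc enolates; the quaternary centres are not involved.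

**Step 3**
Reactants: 3 rac-(1R,5R)-1,5-dimethylbicyclo[3.2.0]heptan-6-one
Product: 4 (1R,4'R,5R,5'R)-1,5-dimethyl-4',5'-diphenylspiro[bicyclo[3.2.0]heptane-6,2'-[1,3]dioxolane]
Conditions: (1R,2R)-1,2-diphenylethane-1,2-diol, TsOH·H2O (cat.), toluene, reflux (Dean–Stark)
Reagents that add atoms: (1R,2R)-1,2-diphenylethane-1,2-diol O[C@H](c1ccccc1)[C@H](O)c1ccccc1
Why: Acid-catalysed ketalisation of the strained ketone with a C2-symmetric diol creates no new stereocentre, so exactly two diastereomeric ketals form, one from each enantiomer of 3, and 4 should be separable from its (1S,5S)-derived diastereomer by chromatography or crystallisation (classical resolution; configuration of 4 to be confirmed by X-ray analysis).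

**Step 4**
Reactants: 4 (1R,4'R,5R,5'R)-1,5-dimethyl-4',5'-diphenylspiro[bicyclo[3.2.0]heptane-6,2'-[1,3]dioxolane]
Product: 5 (1R,5R)-1,5-dimethylbicyclo[3.2.0]heptan-6-one
Conditions: 2 M HCl, THF, 50 °C
Reagents that add atoms: water O
Why: Acid hydrolysis of the ketal returns the ketone; both stereocentres are quaternary and cannot epimerise.

**Step 5**
Reactants: 6 4-methoxy-2-methylphenol
Product: 7 allyl 4-methoxy-2-methylphenyl ether
Conditions: allyl bromide, K2CO3, acetone, reflux
Reagents that add atoms: allyl bromide C=CCBr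
Why: Williamson ether synthesis on the phenoxide with a reactive allylic halide.

**Step 6**
Reactants: 7 allyl 4-methoxy-2-methylphenyl ether
Product: 8 2-allyl-4-methoxy-6-methylphenol
Conditions: N,N-diethylaniline, 200 °C
Reagents that add atoms: none
Why: Aromatic Claisen rearrangement ([3,3]-sigmatropic shift then enolisation) to the only free ortho position, the para position being blocked by methoxy.

**Step 7**
Reactants: 8 2-allyl-4-methoxy-6-methylphenol
Product: 9 tert-butyl(2-allyl-4-methoxy-6-methylphenoxy)dimethylsilane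
Conditions: TBSCl, imidazole, DMF, 40 °C
Reagents that add atoms: tert-butyldimethylsilyl chloride CC(C)(C)[Si](C)(C)Cl
Why: Silylation of the phenol, which shields it from periodate in step 8 and from the Mitsunobu reagents in step 15.

**Step 8**
Reactants: 9 tert-butyl(2-allyl-4-methoxy-6-methylphenoxy)dimethylsilane
Product: 11 2-Ar-acetaldehyde, via vicinal diol 10 (not isolated)
Conditions: OsO4 (cat.), NaIO4, 2,6-lutidine, dioxane/H2O, 23 °C
Reagents that add atoms: osmium tetroxide O=[Os](=O)(=O)=O (oxygen carrier); sodium periodate [Na+].[O-]I(=O)(=O)=O (terminal oxidant)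
Why: Lemieux–Johnson oxidation: dihydroxylation of the terminal alkene then periodate cleavage of the diol, which spares the electron-rich silylated arene better than ozone would.

**Step 9**
Reactants: 11 2-Ar-acetaldehyde
Product: 12 rac-1-Ar-but-3-yn-2-ol
Conditions: HC≡CMgBr, THF, −20 → 0 °C
Reagents that add atoms: ethynylmagnesium bromide C#C[Mg]Br
Why: Grignard addition of the weakly basic acetylide to the aldehyde at low temperature, which limits enolisation; the carbinol centre is racemic and later erased.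

**Step 10**
Reactants: 12 rac-1-Ar-but-3-yn-2-ol
Product: 14 rac-(3Z)-1-Ar-4-iodo-3-methylbut-3-en-2-ol, via cyclic alkenylmagnesium alkoxide 13 (not isolated)
Conditions: MeMgBr (3 equiv), CuI (10 mol %), Et2O, −10 → 23 °C; then I2, THF, −20 °C
Reagents that add atoms: methylmagnesium bromide C[Mg]Br; iodine II
Why: Copper-catalysed anti-carbomagnesiation of the propargylic magnesium alkoxide puts methyl on the internal carbon and magnesium on the terminal carbon inside a five-membered chelate (13), and iodinolysis with retention gives the (Z)-iodide with iodine cis to the carbinol carbon.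

**Step 11**
Reactants: 14 rac-(3Z)-1-Ar-4-iodo-3-methylbut-3-en-2-ol; 15 2-methylpent-4-yn-2-ol
Product: 16 rac-(3Z)-1-Ar-3,8-dimethylnon-3-en-5-yne-2,8-diol
Conditions: Pd(PPh3)2Cl2 (3 mol %), CuI (5 mol %), Et3N, THF, 23 °C
Reagents that add atoms: none
Why: Sonogashira coupling of an alkenyl iodide with a terminal alkyne proceeds with retention of alkene geometry; room temperature is kept so that the (Z)-enynol does not cycloisomerise to a furan.

**Step 12**
Reactants: 16 rac-(3Z)-1-Ar-3,8-dimethylnon-3-en-5-yne-2,8-diol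
Product: 17 rac-(3Z)-1-Ar-3,8-dimethyl-2,8-bis(triethylsilyloxy)non-3-en-5-yne
Conditions: Et3SiOTf (2.5 equiv), 2,6-lutidine, CH2Cl2, −78 → 0 °C
Reagents that add atoms: triethylsilyl trifluoromethanesulfonate CC[Si](CC)(CC)OS(=O)(=O)C(F)(F)F
Why: The silyl triflate silylates both the secondary allylic and the tertiary alcohol, removing protic and isomerisable groups before the nickel step.

**Step 13**
Reactants: 5 (1R,5R)-1,5-dimethylbicyclo[3.2.0]heptan-6-one; 17 rac-(3Z)-1-Ar-3,8-dimethyl-2,8-bis(triethylsilyloxy)non-3-en-5-yne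
Product: 20 (3aR,7aR)-6-[(1Z)-4-Ar-2-methyl-3-(triethylsilyloxy)but-1-en-1-yl]-3a,7a-dimethyl-5-[2-methyl-2-(triethylsilyloxy)propyl]-1,2,3,3a,7,7a-hexahydro-4H-inden-4-one (both epimers at the silyloxy carbon), via oxanickelacyclopentene 18 (not isolated), via nickelacycloheptenone 19 (not isolated)
Conditions: Ni(cod)2 (10 mol %), PCy3 (20 mol %), 5 (1.5 equiv), toluene, 100 °C, argon
Reagents that add atoms: none
Why: Zerovalent nickel couples the carbonyl of 5 with the alkyne of 17 by oxidative cyclisation to the spiro oxanickelacyclopentene 18 (divalent nickel); β-carbon elimination opens the four-membered ring at its acyl–CH2 bond to the seven-membered nickelacycle 19, and C(sp2)–C(sp3) reductive elimination gives 20 and returns the catalyst. The closest known reaction type is the nickel-catalysed intermolecular insertion of internal alkynes into cyclobutanones (formal [4+2]), and the enyne orientation is modelled on nickel-catalysed couplings of 1,3-enynes with aldehydes. The six-membered ring is closed by two-carbon ring expansion of the cyclobutanone: the alkyne carbons become C5 and C6 of the indenone and are stitched in between the former carbonyl carbon (C4) and the former ring CH2 (C7), the last bond by reductive elimination from 19, while the cyclopentane ring is only carried along. No stereocentre is formed: C3a and C7a are the bridgeheads of 5, are not touched and keep the (R,R) configuration fixed by the resolution. Two selectivities are needed: cleavage of the acyl–CH2 bond rather than the acyl–C(quaternary) bond, secured because β-carbon elimination then gives a primary alkylnickel and avoids the fully substituted bridgehead; and the alkyne orientation, secured by the conjugated, α-branched alkenyl group of 17, which ends on the nickel-bound carbon through η3-type stabilisation while the carbon bearing CH2C(Me)2OSiEt3 bonds to the carbonyl carbon. The silyl ethers keep both hydroxyls and the phenol away from the electron-rich nickel centre.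

**Step 14**
Reactants: 20 (3aR,7aR)-6-[(1Z)-4-Ar-2-methyl-3-(triethylsilyloxy)but-1-en-1-yl]-3a,7a-dimethyl-5-[2-methyl-2-(triethylsilyloxy)propyl]-1,2,3,3a,7,7a-hexahydro-4H-inden-4-one
Product: 21 (3aR,7aR)-6-[(1Z)-4-Ar-3-hydroxy-2-methylbut-1-en-1-yl]-5-(2-hydroxy-2-methylpropyl)-3a,7a-dimethyl-1,2,3,3a,7,7a-hexahydro-4H-inden-4-one (both carbinol epimers)
Conditions: PPTS (cat.), MeOH/CH2Cl2, 23 → 40 °C
Reagents that add atoms: none
Why: Mild acid-catalysed methanolysis cleaves the two alkyl triethylsilyl ethers while the aryl tert-butyldimethylsilyl ether, which is stable to weak acid, stays; the allylic carbinol is deactivated towards ionisation by conjugation with the enone.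

**Step 15**
Reactants: 21 (3aR,7aR)-6-[(1Z)-4-Ar-3-hydroxy-2-methylbut-1-en-1-yl]-5-(2-hydroxy-2-methylpropyl)-3a,7a-dimethyl-1,2,3,3a,7,7a-hexahydro-4H-inden-4-one
Product: 24 (3aR,7aR)-6-[(2E)-4-Ar-2-methylbut-2-en-1-yl]-5-(2-hydroxy-2-methylpropyl)-3a,7a-dimethyl-1,2,3,3a,7,7a-hexahydro-4H-inden-4-one, via N-allyl-N-sulfonylhydrazine 22 (not isolated), via allylic diazene 23 (not isolated)
Conditions: 2-O2NC6H4SO2NHNH2, PPh3, DEAD, N-methylmorpholine, −30 °C; then 23 °C
Reagents that add atoms: none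
Why: Reductive 1,3-transposition of an allylic alcohol: Mitsunobu displacement by 2-nitrobenzenesulfonylhydrazide (the tertiary alcohol and the hindered ketone are inert), loss of sulfinic acid to diazene 23 and retro-ene loss of N2 deliver hydrogen to C1' and move the alkene to C2'=C3'; because the indenone ring is cis to the carbinol carbon, allylic 1,3-strain should force the CH2Ar group outward in the transition state and give the (E)-alkene.

**Step 16**
Reactants: 24 (3aR,7aR)-6-[(2E)-4-Ar-2-methylbut-2-en-1-yl]-5-(2-hydroxy-2-methylpropyl)-3a,7a-dimethyl-1,2,3,3a,7,7a-hexahydro-4H-inden-4-one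
Product: 25 (3aR,7aR)-5-(2-hydroxy-2-methylpropyl)-6-[(2E)-4-(2-hydroxy-5-methoxy-3-methylphenyl)-2-methylbut-2-en-1-yl]-3a,7a-dimethyl-1,2,3,3a,7,7a-hexahydro-4H-inden-4-one
Conditions: Bu4NF, AcOH, THF, 0 °C
Reagents that add atoms: none
Why: Fluoride cleaves the aryl silyl ether under buffered conditions that leave the enone, the skipped diene and the tertiary alcohol untouched.

**Compound list**
1 | 1,2-dimethylcyclopentene | CC1=C(C)CCC1 | starting material
2 | rac-(1S,5R)-7,7-dichloro-1,5-dimethylbicyclo[3.2.0]heptan-6-one | O=C1[C@]2(C)CCC[C@]2(C)C1(Cl)Cl | intermediate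
3 | rac-(1R,5R)-1,5-dimethylbicyclo[3.2.0]heptan-6-one | O=C1[C@]2(C)CCC[C@]2(C)C1 | intermediate
4 | (1R,4'R,5R,5'R)-1,5-dimethyl-4',5'-diphenylspiro[bicyclo[3.2.0]heptane-6,2'-[1,3]dioxolane] | C12(O[C@H](c3ccccc3)[C@@H](c3ccccc3)O1)[C@]1(C)CCC[C@]1(C)C2 | intermediate
5 | (1R,5R)-1,5-dimethylbicyclo[3.2.0]heptan-6-one | O=C1[C@]2(C)CCC[C@]2(C)C1 | intermediate
6 | 4-methoxy-2-methylphenol | COc1ccc(O)c(C)c1 | starting material
7 | allyl 4-methoxy-2-methylphenyl ether | C=CCOc1ccc(OC)cc1C | intermediate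
8 | 2-allyl-4-methoxy-6-methylphenol | C=CCc1cc(OC)cc(C)c1O | intermediate
9 | tert-butyl(2-allyl-4-methoxy-6-methylphenoxy)dimethylsilane | C=CCc1cc(OC)cc(C)c1O[Si](C)(C)C(C)(C)C | intermediate
10 | rac-3-[2-(tert-butyldimethylsilyloxy)-5-methoxy-3-methylphenyl]propane-1,2-diol | OCC(O)Cc1cc(OC)cc(C)c1O[Si](C)(C)C(C)(C)C | intermediate
11 | 2-[2-(tert-butyldimethylsilyloxy)-5-methoxy-3-methylphenyl]acetaldehyde | O=CCc1cc(OC)cc(C)c1O[Si](C)(C)C(C)(C)C | intermediate
12 | rac-1-[2-(tert-butyldimethylsilyloxy)-5-methoxy-3-methylphenyl]but-3-yn-2-ol | C#CC(O)Cc1cc(OC)cc(C)c1O[Si](C)(C)C(C)(C)C | intermediate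
13 | 5-{[2-(tert-butyldimethylsilyloxy)-5-methoxy-3-methylphenyl]methyl}-4-methyl-2,5-dihydro-1,2-oxamagnesole (cyclic alkenylmagnesium alkoxide) | CC1=C[Mg]OC1Cc1cc(OC)cc(C)c1O[Si](C)(C)C(C)(C)C | intermediate
14 | rac-(3Z)-1-[2-(tert-butyldimethylsilyloxy)-5-methoxy-3-methylphenyl]-4-iodo-3-methylbut-3-en-2-ol | I/C=C(/C)C(O)Cc1cc(OC)cc(C)c1O[Si](C)(C)C(C)(C)C | intermediate
15 | 2-methylpent-4-yn-2-ol | C#CCC(C)(C)O | starting material
16 | rac-(3Z)-1-[2-(tert-butyldimethylsilyloxy)-5-methoxy-3-methylphenyl]-3,8-dimethylnon-3-en-5-yne-2,8-diol | CC(C)(O)CC#C/C=C(/C)C(O)Cc1cc(OC)cc(C)c1O[Si](C)(C)C(C)(C)C | intermediate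
17 | rac-(3Z)-1-[2-(tert-butyldimethylsilyloxy)-5-methoxy-3-methylphenyl]-3,8-dimethyl-2,8-bis(triethylsilyloxy)non-3-en-5-yne | CC[Si](CC)(CC)OC(C)(C)CC#C/C=C(/C)C(O[Si](CC)(CC)CC)Cc1cc(OC)cc(C)c1O[Si](C)(C)C(C)(C)C | intermediate
18 | spiro oxanickelacyclopentene (divalent nickel, PCy3-ligated; the P–Ni coordination is written with formal charges) from carbonyl–alkyne oxidative cyclisation | CC[Si](CC)(CC)OC(C)(C)CC1=C(/C=C(/C)C(O[Si](CC)(CC)CC)Cc2cc(OC)cc(C)c2O[Si](C)(C)C(C)(C)C)[Ni-]([P+](C2CCCCC2)(C2CCCCC2)C2CCCCC2)OC13[C@]2(C)CCC[C@]2(C)C3 | intermediate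
19 | seven-membered nickelacycloheptenone (divalent nickel, PCy3-ligated; the P–Ni coordination is written with formal charges) after β-carbon elimination | [Ni-]1([P+](C2CCCCC2)(C2CCCCC2)C2CCCCC2)C(/C=C(/C)C(O[Si](CC)(CC)CC)Cc2cc(OC)cc(C)c2O[Si](C)(C)C(C)(C)C)=C(CC(C)(C)O[Si](CC)(CC)CC)C(=O)[C@]2(C)CCC[C@]2(C)C1 | intermediate
20 | (3aR,7aR)-6-{(1Z)-4-[2-(tert-butyldimethylsilyloxy)-5-methoxy-3-methylphenyl]-2-methyl-3-(triethylsilyloxy)but-1-en-1-yl}-3a,7a-dimethyl-5-[2-methyl-2-(triethylsilyloxy)propyl]-1,2,3,3a,7,7a-hexahydro-4H-inden-4-one (both epimers at the silyloxy carbon) | CC(C)(C)[Si](C)(C)Oc1c(C)cc(OC)cc1CC(O[Si](CC)(CC)CC)/C(C)=C\C2=C(CC(C)(C)O[Si](CC)(CC)CC)C(=O)[C@]3(C)CCC[C@]3(C)C2 | intermediate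
21 | (3aR,7aR)-6-{(1Z)-4-[2-(tert-butyldimethylsilyloxy)-5-methoxy-3-methylphenyl]-3-hydroxy-2-methylbut-1-en-1-yl}-5-(2-hydroxy-2-methylpropyl)-3a,7a-dimethyl-1,2,3,3a,7,7a-hexahydro-4H-inden-4-one (both carbinol epimers) | CC(C)(C)[Si](C)(C)Oc1c(C)cc(OC)cc1CC(O)/C(C)=C\C2=C(CC(C)(C)O)C(=O)[C@]3(C)CCC[C@]3(C)C2 | intermediate
22 | N-allylic N-(2-nitrobenzenesulfonyl)hydrazine formed from 21 by Mitsunobu displacement | CC(C)(C)[Si](C)(C)Oc1c(C)cc(OC)cc1CC(N(N)S(=O)(=O)c1ccccc1[N+](=O)[O-])/C(C)=C\C2=C(CC(C)(C)O)C(=O)[C@]3(C)CCC[C@]3(C)C2 | intermediate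
23 | allylic monoalkyl diazene | CC(C)(C)[Si](C)(C)Oc1c(C)cc(OC)cc1CC(N=N)/C(C)=C\C2=C(CC(C)(C)O)C(=O)[C@]3(C)CCC[C@]3(C)C2 | intermediate
24 | (3aR,7aR)-6-{(2E)-4-[2-(tert-butyldimethylsilyloxy)-5-methoxy-3-methylphenyl]-2-methylbut-2-en-1-yl}-5-(2-hydroxy-2-methylpropyl)-3a,7a-dimethyl-1,2,3,3a,7,7a-hexahydro-4H-inden-4-one | CC(C)(C)[Si](C)(C)Oc1c(C)cc(OC)cc1C/C=C(\C)CC2=C(CC(C)(C)O)C(=O)[C@]3(C)CCC[C@]3(C)C2 | intermediate
25 | (3aR,7aR)-5-(2-hydroxy-2-methylpropyl)-6-[(2E)-4-(2-hydroxy-5-methoxy-3-methylphenyl)-2-methylbut-2-en-1-yl]-3a,7a-dimethyl-1,2,3,3a,7,7a-hexahydro-4H-inden-4-one | COc1cc(C)c(O)c(C/C=C(\C)CC2=C(CC(C)(C)O)C(=O)[C@]3(C)CCC[C@]3(C)C2)c1 | target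

**Step count**
Total: 16 steps. Longest linear sequence: 12 steps (steps 5–16, from 6); the cyclobutanone branch (steps 1–4) joins at step 13.

**Steps most likely to fail**

1. Step 13. What may go wrong: oxidative cyclisation at the crowded carbonyl of 5 may be slow, so that the conjugated enyne 17 is consumed by nickel-mediated self-coupling; the silyloxy-bearing carbon cis to the alkyne may also hinder coordination of the enyne. The fallback sets out from 11 (and uses 5 and 15) and comes back at 25; it gives up the helper alkene and accepts a separation of regioisomers. Aldehyde 11 is olefinated with ethyl 2-(triphenylphosphoranylidene)propanoate (Wittig, E-selective) to ethyl (2E)-4-Ar-2-methylbut-2-enoate F1, which is reduced with diisobutylaluminium hydride to (2E)-4-Ar-2-methylbut-2-en-1-ol F2 and converted with CBr4 and PPh3 into (2E)-4-Ar-1-bromo-2-methylbut-2-ene F3. Coupling with 15 (CuI, K2CO3, NaI, DMF) gives the skipped enynol (7E)-9-Ar-2,7-dimethylnon-7-en-4-yn-2-ol F4, which is silylated with Et3SiOTf to its triethylsilyl ether F5. Insertion of this non-conjugated alkyne into 5 with the same nickel catalyst should give the doubly silylated form of the target F6 beside its regioisomer F7 with the two side arms exchanged; they are separated by chromatography, since no group steers the alkyne orientation. Bu4NF then removes both silyl groups of F6 and gives 25.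

2. Step 15. What may go wrong: the Mitsunobu displacement at the crowded secondary dienyl carbinol may be slow, so that elimination or attack at the distal alkene carbon competes. The fallback sets out from 21 and comes back at 24. Oxidation of 21 with Dess–Martin periodinane gives the side-chain ketone (3aR,7aR)-6-[(1Z)-4-Ar-2-methyl-3-oxobut-1-en-1-yl]-5-(2-hydroxy-2-methylpropyl)-3a,7a-dimethyl-1,2,3,3a,7,7a-hexahydro-4H-inden-4-one F8. Condensation with 4-methylbenzenesulfonohydrazide, which should occur only at this unhindered carbonyl, gives tosylhydrazone F9. Catecholborane reduces the C=N bond to the allylic N'-tosylhydrazine F10, and NaOAc·3H2O at 60 °C expels sulfinate to the same diazene 23, which loses N2 to 24 (alkene-transposing deoxygenation of an unsaturated tosylhydrazone).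

3. Step 3. What may go wrong: the two diastereomeric ketals differ only in a compact hydrocarbon part and may co-elute or co-crystallise, leaving the resolution incomplete. The fallback sets out from 3 and comes back at 5. It is an enzymatic kinetic resolution with a ketoreductase (NADPH-dependent alcohol dehydrogenase, glucose and glucose dehydrogenase for recycling, phosphate buffer/DMSO, 30 °C), chosen by screening so that only the (1S,5S) ketone is reduced, to (1S,5S,6R)-1,5-dimethylbicyclo[3.2.0]heptan-6-ol F11. The untouched ketone 5 is then separated from the alcohol on silica.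

**Further compounds**
F1 | step 13 | ethyl (2E)-4-[2-(tert-butyldimethylsilyloxy)-5-methoxy-3-methylphenyl]-2-methylbut-2-enoate | CCOC(=O)/C(C)=C/Cc1cc(OC)cc(C)c1O[Si](C)(C)C(C)(C)C
F2 | step 13 | (2E)-4-[2-(tert-butyldimethylsilyloxy)-5-methoxy-3-methylphenyl]-2-methylbut-2-en-1-ol | OC/C(C)=C/Cc1cc(OC)cc(C)c1O[Si](C)(C)C(C)(C)C
F3 | step 13 | (2E)-4-[2-(tert-butyldimethylsilyloxy)-5-methoxy-3-methylphenyl]-1-bromo-2-methylbut-2-ene | BrC/C(C)=C/Cc1cc(OC)cc(C)c1O[Si](C)(C)C(C)(C)C
F4 | step 13 | (7E)-9-[2-(tert-butyldimethylsilyloxy)-5-methoxy-3-methylphenyl]-2,7-dimethylnon-7-en-4-yn-2-ol | CC(C)(O)CC#CC/C(C)=C/Cc1cc(OC)cc(C)c1O[Si](C)(C)C(C)(C)C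
F5 | step 13 | triethylsilyl ether of F4 | CC[Si](CC)(CC)OC(C)(C)CC#CC/C(C)=C/Cc1cc(OC)cc(C)c1O[Si](C)(C)C(C)(C)C
F6 | step 13 | (3aR,7aR)-6-{(2E)-4-[2-(tert-butyldimethylsilyloxy)-5-methoxy-3-methylphenyl]-2-methylbut-2-en-1-yl}-3a,7a-dimethyl-5-[2-methyl-2-(triethylsilyloxy)propyl]-1,2,3,3a,7,7a-hexahydro-4H-inden-4-one | CC(C)(C)[Si](C)(C)Oc1c(C)cc(OC)cc1C/C=C(\C)CC2=C(CC(C)(C)O[Si](CC)(CC)CC)C(=O)[C@]3(C)CCC[C@]3(C)C2
F7 | step 13 | (3aR,7aR)-5-{(2E)-4-[2-(tert-butyldimethylsilyloxy)-5-methoxy-3-methylphenyl]-2-methylbut-2-en-1-yl}-3a,7a-dimethyl-6-[2-methyl-2-(triethylsilyloxy)propyl]-1,2,3,3a,7,7a-hexahydro-4H-inden-4-one (regioisomer of F6) | CC[Si](CC)(CC)OC(C)(C)CC2=C(C/C(C)=C/Cc1cc(OC)cc(C)c1O[Si](C)(C)C(C)(C)C)C(=O)[C@]3(C)CCC[C@]3(C)C2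
F8 | step 15 | (3aR,7aR)-6-{(1Z)-4-[2-(tert-butyldimethylsilyloxy)-5-methoxy-3-methylphenyl]-2-methyl-3-oxobut-1-en-1-yl}-5-(2-hydroxy-2-methylpropyl)-3a,7a-dimethyl-1,2,3,3a,7,7a-hexahydro-4H-inden-4-one | CC(C)(C)[Si](C)(C)Oc1c(C)cc(OC)cc1CC(=O)/C(C)=C\C2=C(CC(C)(C)O)C(=O)[C@]3(C)CCC[C@]3(C)C2
F9 | step 15 | 4-methylbenzenesulfonylhydrazone of F8 at the side-chain ketone | CC(C)(C)[Si](C)(C)Oc1c(C)cc(OC)cc1CC(=NNS(=O)(=O)c1ccc(C)cc1)/C(C)=C\C2=C(CC(C)(C)O)C(=O)[C@]3(C)CCC[C@]3(C)C2
F10 | step 15 | allylic N'-(4-methylbenzenesulfonyl)hydrazine from reduction of F9 | CC(C)(C)[Si](C)(C)Oc1c(C)cc(OC)cc1CC(NNS(=O)(=O)c1ccc(C)cc1)/C(C)=C\C2=C(CC(C)(C)O)C(=O)[C@]3(C)CCC[C@]3(C)C2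
F11 | step 3 | (1S,5S,6R)-1,5-dimethylbicyclo[3.2.0]heptan-6-ol | O[C@H]1[C@@]2(C)CCC[C@@]2(C)C1
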